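Watch the time first, for product in the oak run starts late and then climbs: it reads 0.5% after 2.00 min but 20.8% after 15.0 min.

| flask | substrate | partner | temperature | remark | time |
|---|---|---|---|---|---|
| maple | 1.4 M | 1.2 M | 45 °C | run made earlier |  |
| oak | 1.4 M | 2.1 M | 70 °C | run made earlier |  |
| summer | 1.4 M | 3.00 M | 90 °C |  | 80 min |
| dawn | 1.4 M | 1.68 M | 50 °C |  | 80 min |

| run | time / min | product / % |
|---|---|---|
| maple | 15.0 | 0.3 |
| maple | 30.0 | 1.5 |
| maple | 50.0 | 0.6 |
| maple | 60.0 | 0.5 |
| maple | 80.0 | 2.6 |
| oak | 2.00 | 0.5 |
| oak | 4.00 | 1.2 |
| oak | 10.0 | 8.9 |
| oak | 15.0 | 20.8 |
| oak | 30.0 | 52.5 |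

(standard deviation of a reading: 0.5 percentage points)

- which of the two ends with the higher amount of product, in percent of the substrate charged ("neither" if they lie within 2 percentage points) (summer / dawn / neither)
- product at the end, in percent of the substrate charged, summer
- product at the end, in percent of the substrate charged, dawn

- the analysis behind the earlier runs scatters by 0.5 percentage points, standard deviation

Keep one ledger per flask in shares of the substrate charged, with substrate as the limiting reagent, since partner stands at 1.20 equivalents in dawn and 2.14 in summer. It has two entries that sum to the charge: product, and a rest whose form the readings do not show.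

For the product entry, replace the bent curve by its start: oak's reading at 10.0 min gives 33.5 min as the filling time, the time divided by the square root of the product share, so that product is time over filling time, squared. Check what this replacement costs: it gives 20.0% at 15.0 min against 20.8% read, but 80.2% at 30.0 min against 52.5%, so use it while product is small.

Maple's last reading, 2.6% with its scatter of 0.5 percentage points, gives 496 min. Take partner as first order and spread the remaining factor of 125 evenly in its logarithm between 45 °C and 70 °C. My reckoning then gives dawn 259 min, which is longer than the run, so book 9.56% to product and 90.4% to the rest. Summer, extrapolated, gets 4.06 min, far shorter than its 80 min, so the rule is out of its range there; book the whole charge to product.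

The forecast gives summer as the higher, with 95% for summer and 7% for dawn, a dawn figure below mine, and says: “Summer is hotter, has more partner, and runs far beyond oak's timescale, so it should be essentially complete.”

The flask gives >99.9% in summer and 10.5% in dawn, so summer ends higher, and dawn's rest divides into 47.2% substrate and 42.3% open intermediate.

    partner → second intermediate (k = 0.380 h⁻¹, Ea = 114 kJ mol⁻¹)
    substrate ⇌ open intermediate (K = 4.30, k = 0.630 h⁻¹, Ea = 99.0 kJ mol⁻¹, ΔH = 19.0 kJ mol⁻¹)
    open intermediate + second intermediate → product (k = 0.740 M⁻¹ h⁻¹, Ea = 58.0 kJ mol⁻¹)
    (constants at 50 °C)

Read dawn's filling time from its result, 247 min, then cut partner to 0.42 M in the neighbour flask, where its 0.300 equiv makes partner the limiting reagent. The filling time lengthens to 494 min, which books 2.62% to product. At 80.0 min the neighbour flask holds 48% substrate, 49.6% open intermediate and 2.84% product.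

All runs were computed for an exercise; scatter was added.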